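**Retrosynthetic overview**
1. Both benzene rings are bought intact in 2,4,6-trimethoxytoluene (1). No ring is formed at any stage, and the symmetry of the target lets 1 serve as both halves.
2. Electrophilic half: aryl iodide 2, made from 1. One-carbon linchpin: a CO ligand of Cr(CO)6 (3).
3. Nucleophilic half: aryllithium 4 (from 1) adds to 3 to give lithium aroylchromate 5, a metal-stabilised aroyl anion.
4. Key disconnection: the aryl–C(=O) bond of hexamethyl ether 6 leads back to 5 + 2. The acyl carbon and the C–I carbon are both electrophilic by nature, and they are joined under palladium catalysis.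
5. Final operation: twofold chelation-controlled ortho-O-demethylation of 6 through boron ester 7 gives target 8.

Assumption: the SMILES has no stereodescriptor and the molecule has no stereocentre. The helical conformers of the benzophenone interconvert freely at room temperature, so the target is achiral and needs no enantiocontrol.

**Step 1**
Reactants: 1 2,4,6-trimethoxytoluene
Product: 2 3-iodo-2,4,6-trimethoxytoluene
Conditions: NIS (1.0 equiv), TFA (10 mol %), MeCN, 0 °C to rt, 1 h, dark
Reagents that add atoms: N-iodosuccinimide (NIS), O=C1CCC(=O)N1I
Why: Electrophilic aromatic iodination; the two free ring positions of 1 are equivalent and each is activated by two ortho and one para methoxy group, so one equivalent of NIS gives a single mono-iodide, and no stereocentre is formed.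

**Step 2**
Reactants: 1 2,4,6-trimethoxytoluene; 2 3-iodo-2,4,6-trimethoxytoluene; 3 hexacarbonylchromium Cr(CO)6
Product: 6 2,2',4,4',6,6'-hexamethoxy-3,3'-dimethylbenzophenone, via aryllithium 4 (not isolated), via lithium aroylchromate 5 (not isolated)
Conditions: 1 (1.15 equiv), n-BuLi (1.1 equiv), THF, 0 °C to rt, 2 h; Cr(CO)6 (1.1 equiv), 0 °C to rt, 2 h; then 2 (1.0 equiv), Pd2(dba)3 (2.5 mol %), P(2-furyl)3 (10 mol %), THF, 60 °C, 16 h, argon; air, filtration through SiO2
Reagents that add atoms: hexacarbonylchromium Cr(CO)6 (3, supplies the C=O unit), [Cr].[C-]#[O+].[C-]#[O+].[C-]#[O+].[C-]#[O+].[C-]#[O+].[C-]#[O+]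
Why: Proposed new method: n-BuLi removes the ring proton of 1 that sits between two methoxy groups (directed ortho-metalation), 4 adds to a CO ligand of Cr(CO)6 as in the first step of the Fischer carbene synthesis, and the resulting acylate 5 acts as a metal-stabilised aroyl anion that hands its acyl group to the arylpalladium iodide formed from 2 and zerovalent palladium, after which reductive elimination from a flat aroyl(aryl)palladium species (speeded up by the four ortho substituents, with no crowded tetrahedral carbon ever built) closes the aryl–C(=O) bond between two carbons that are both electrophilic by nature; the closest known reaction types are the palladium-catalysed acyl transfer from acylchromates or acylferrates to aryl or allyl halides and the reversed-polarity cross-coupling of acylsilanes with aryl bromides; no stereocentre is formed.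

**Step 3**
Reactants: 6 2,2',4,4',6,6'-hexamethoxy-3,3'-dimethylbenzophenone
Product: 8 2,2'-dihydroxy-4,4',6,6'-tetramethoxy-3,3'-dimethylbenzophenone, via bis(dichloroboryl) ether 7 (not isolated)
Conditions: BCl3 (3 equiv, 1 M in CH2Cl2), CH2Cl2, −78 °C to 0 °C, 3 h; then 1 M aq HCl, rt
Reagents that add atoms: none
Why: Chelation-controlled Lewis-acid ether cleavage; BCl3 bound to the ketone oxygen reaches only the methoxy groups ortho to the carbonyl through a six-membered chelate, and on each ring the 2-methoxy group buttressed by the 3-methyl group is twisted out of conjugation, more basic and more strained, so it is cleaved first while the boron chelate then shields the 6-methoxy group; no stereocentre is involved.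

**Compound list**
1 | 2,4,6-trimethoxytoluene (achiral) | COc1cc(OC)c(C)c(OC)c1 | starting material
2 | 3-iodo-2,4,6-trimethoxytoluene (2-iodo-1,3,5-trimethoxy-4-methylbenzene, achiral) | COc1cc(OC)c(I)c(OC)c1C | intermediate
3 | hexacarbonylchromium, Cr(CO)6 | [Cr].[C-]#[O+].[C-]#[O+].[C-]#[O+].[C-]#[O+].[C-]#[O+].[C-]#[O+] | starting material
4 | (2,4,6-trimethoxy-3-methylphenyl)lithium | COc1cc(OC)c([Li])c(OC)c1C | intermediate
5 | lithium pentacarbonyl(2,4,6-trimethoxy-3-methylbenzoyl)chromate | [Li+].[C-]#[O+].[C-]#[O+].[C-]#[O+].[C-]#[O+].[C-]#[O+].COc1cc(OC)c(C(=O)[Cr-])c(OC)c1C | intermediate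
6 | 2,2',4,4',6,6'-hexamethoxy-3,3'-dimethylbenzophenone (achiral) | COc1cc(OC)c(C(=O)c2c(OC)cc(OC)c(C)c2OC)c(OC)c1C | intermediate
7 | 2,2'-bis(dichloroboryloxy)-4,4',6,6'-tetramethoxy-3,3'-dimethylbenzophenone | COc1cc(OC)c(C(=O)c2c(OC)cc(OC)c(C)c2OB(Cl)Cl)c(OB(Cl)Cl)c1C | intermediate
8 | 2,2'-dihydroxy-4,4',6,6'-tetramethoxy-3,3'-dimethylbenzophenone (achiral) | COc1cc(OC)c(C(=O)c2c(OC)cc(OC)c(C)c2O)c(O)c1C | target

**Total step count:** 3
**Longest linear sequence:** 3 steps (1 → 2 → 6 → 8)

**Steps most likely to fail**

**Step 2 (highest risk).** Acyl transfer from chromium to a doubly ortho-substituted arylpalladium iodide may lose out to carbonyl scrambling, benzil formation or reduction of 2. The fallback sets out from 1 and comes back to the route at 6. It keeps an aroyl anion but releases it by loss of CO2.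
- Friedel–Crafts acylation of 1 with ethyl chlorooxoacetate and TiCl4 (CH2Cl2, −20 °C) gives ethyl 2-oxo-2-(2,4,6-trimethoxy-3-methylphenyl)acetate F1.
- KOH in EtOH turns F1 into potassium 2-oxo-2-(2,4,6-trimethoxy-3-methylphenyl)acetate F2.
- Decarboxylative cross-coupling of F2 with 2 (CuBr/1,10-phenanthroline, Pd(acac)2/P(o-tol)3, NMP–quinoline, 160–170 °C) passes an aroylcopper species to the arylpalladium iodide and gives 6.

**Step 3.** The cleavage may stop at the mono-phenol, attack the 6-methoxy groups, or give regioisomer mixtures. The fallback sets out from 6 and comes back at 8. It replaces selective deprotection with global ortho-deprotection followed by selective re-methylation.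
- Excess BCl3 (8 equiv, CH2Cl2, rt) strips all four ortho methoxy groups to give 2,2',6,6'-tetrahydroxy-4,4'-dimethoxy-3,3'-dimethylbenzophenone F3.
- MeI (2.0 equiv) with K2CO3 in acetone then methylates only the unhindered 6- and 6'-hydroxy groups. The 2- and 2'-hydroxy groups are shielded by the neighbouring methyl group and held in the hydrogen bond to the carbonyl. The product is 8.

**Step 1 (lowest risk).** Di-iodination or oxidation of the very electron-rich ring is possible. The fallback sets out from 1 and comes back at 2. It replaces electrophilic substitution with directed metalation: 1 is lithiated with n-BuLi (THF, 0 °C to rt) to 4, which is quenched with I2 at −78 °C to give 2 with exactly one iodine. New compounds on this way: none F0.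

**Further compounds**
F0 | step 1 | none | none
F1 | step 2 | ethyl 2-oxo-2-(2,4,6-trimethoxy-3-methylphenyl)acetate | CCOC(=O)C(=O)c1c(OC)cc(OC)c(C)c1OC
F2 | step 2 | potassium 2-oxo-2-(2,4,6-trimethoxy-3-methylphenyl)acetate | [K+].[O-]C(=O)C(=O)c1c(OC)cc(OC)c(C)c1OC
F3 | step 3 | 2,2',6,6'-tetrahydroxy-4,4'-dimethoxy-3,3'-dimethylbenzophenone | COc1cc(O)c(C(=O)c2c(O)cc(OC)c(C)c2O)c(O)c1C
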